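At the last reading, 4.00 h, I set one column of each earlier run against another.

| flask | J | Q | remark | time |
|---|---|---|---|---|
| dawn | 0.72 M | 0.79 equiv | run made earlier |  |
| summer | 0.72 M | 2.3 equiv | run made earlier |  |
| oak | 0.72 M | 1.50 equiv |  | 6.0 h |
| birch | 0.72 M | 0.600 equiv |  | 6.0 h |

| run | time / h | E / % | J / % | J.J.Q / % | X / % | J.Q / % |
|---|---|---|---|---|---|---|
| dawn | 1.00 | 2.8 | 58.1 | 2.9 | 22.3 | 15.4 |
| dawn | 2.00 | 3.7 | 41.7 | 5.8 | 29.4 | 20.0 |
| dawn | 3.00 | 3.9 | 33.4 | 8.9 | 32.7 | 21.4 |
| dawn | 4.00 | 4.2 | 27.9 | 10.6 | 35.6 | 21.6 |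
| summer | 1.00 | 5.3 | 17.2 | 3.1 | 43.0 | 32.0 |
| summer | 2.00 | 6.0 | 4.3 | 4.0 | 49.8 | 36.1 |
| summer | 3.00 | 6.0 | 0.6 | 4.2 | 51.1 | 37.5 |
| summer | 4.00 | 6.5 | 1.0 | 4.3 | 51.7 | 37.9 |

(standard deviation of a reading: 0.3 percentage points)

- which of these there is most of at the end, counted by the J in it, oak (J.J.Q / J / X / J.Q / E)
- which of these there is most of at the end, counted by the J in it, birch (J.J.Q / J / X / J.Q / E)
- how much there is at the end of the one of these that leads, in percent of the J charged: oak
- how much there is at the end of the one of these that leads, in percent of the J charged: birch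

Each Q spent takes one J, but one J.J.Q holds two J on one Q, so Q spent, in percent of the J charged, is the J gone minus the J.J.Q reading divided by 2. The dawn row has J 27.9% and J.J.Q 10.6%, so Q spent was 66.8%, and X 35.6% gives a ratio of 0.533. The summer row has J 1.0% and J.J.Q 4.3%, so Q spent was 96.8%, and X 51.7% gives 0.534. The charges of Q were 0.79 equiv and 2.3 equiv, yet the ratios read alike. I carried their mean, 0.533, as the X share: X formed per Q spent, a selectivity.

In oak, Q spent cannot pass the J charged, so I expected X to lead just under 53.3%. Birch is charged with 0.600 equiv of Q, under one equivalent, so I took Q as the limiting reagent there: I reckoned X within 32.0%, and J ahead of that while J.J.Q stays under 16.0%. Dawn read 10.6% of J.J.Q at 4.00 h, up from 8.9% at 3.00 h, so that reading does not prove the condition for birch at 6.0 h; I expected J to lead birch, with that doubt.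

The forecast said X at 50% for oak and J at 36.3% for birch, with the ground “Q is limiting and about 0.57 equiv is consumed” for birch.

X led oak at 50.0%, and J led birch at 35.4%.

    J + Q → J.Q (k = 0.555 L mol⁻¹ h⁻¹)
    J + Q → X (k = 0.715 L mol⁻¹ h⁻¹)
    J + Q → E (k = 0.0856 L mol⁻¹ h⁻¹)
    J + J.Q → J.J.Q (k = 0.255 L mol⁻¹ h⁻¹)

In oak, X was formed 1.3 times as fast as J.Q at 0.542 h and 1.3 times as fast at 6.00 h, so the split did not move while J fell to 1.20%. Oak had 37% of its Q left, so it spent 94.8% of the J charged, and the X share gives 50.6% of X against 50.0%. A neighbour of oak, with 0.29 M of J, kept 43% of its Q, and the X share gives 45.6% against the 45.1% of X it held.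

The data stem from a simulated flask on assumed constants, noise included.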